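(The numbers of this flask were drawn at random within sensible limits.)

Answer 3 questions about one scheme run in two vessels.

| flask | J | remark | time |
|---|---|---|---|
| red | 10 mM | one stirred flow tank at steady state, fed with the mixture as stated, mean residence time 50 min |  |
| green | 10 mM | everything together in a closed stirred flask, run for 50 min | 50 min |

- the set-up with the highest share of Q in all that became Q or L, at the outlet or at the end ("none" if the first two lie within 2 percentage points) (red / green / none)
- share of Q in all that became Q or L, at the outlet or at the end, red
- share of Q in all that became Q or L, at the outlet or at the end, green

    J → D (k1 = 0.0180 s⁻¹)
    Q ⇌ L (K2 = 1.9, k2 = 5.29 × 10⁻⁴ s⁻¹)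
    D → E (k3 = 3.98 × 10⁻⁴ s⁻¹)
    E → Q (k4 = 7.14 × 10⁻⁴ s⁻¹)
    2 J → J2 (k5 = 0.0848 M⁻¹ s⁻¹)

- a species is counted by the J in it: one J2 counts as two
- for a step with 2 of a species take k times the square, and two of it per event
- the stated concentrations are those of everything mixed, before any reaction; amounts are the same in each set-up
- run time (green): 50 min

Write the balance of L for the red tank at steady state. L has a single source in the scheme, Q, so [Q] times the forward rate equals [L] times the sum of the back rate and the wash-out. Set the three first-order rates side by side:

- forward, Q to L: 0.0317 min⁻¹
- back, L to Q: 0.0167 min⁻¹
- wash-out of the red tank, one over the residence time: 0.0200 min⁻¹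

Read the first two rows together. They give 34.5%, the resting share, back rate over the sum of forward and back: the share of Q in Q plus L under thermodynamic control.

Now add the third row to top and bottom of that fraction. The wash-out is faster than the back rate, and red comes to 53.6%.

Green has no third row, so its balance gives a limit and no number. The pair Q and L in green relaxes with a time constant of 20.6 min, but what enters the pair comes through D, whose time constant by step 3 alone, 41.9 min, is longer. Commit, then, to green above the resting share, and stop there without ranking the set-ups.

The forecast goes further, with green best, 53.6% for red and 62.4% for green: “Green is higher, because its Q is freshly made and not yet equilibrated.”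

The simulation gives green, with red at 53.6% and green at 62.4%. Green has not come to rest at 50.0 min: D holds 29.6% and E 22.6% of the J charged, Q is made 1.65 times faster than it is used up, each step taken net, and the share stands 28 percentage points above the resting share. Leave green until 500 min: D falls to 0% and E to 0%, Q goes from 27.1% to 33.0%, L goes from 16.3% to 62.6%, and the share drops to 34.5%, level with the resting share.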